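In a one-step world, one rate constant turns time into percent reacted. This flask has a chain instead. Substrate passes over free catalyst to intermediate, intermediate takes up reagent on second catalyst to give target, and target reacts with substrate to give side product.

in all of them: gas 130 mM (held); free catalyst 15 mol%
- west: substrate 0.27 M; second catalyst 0.05 mol%; temperature 35 °C; run made earlier
- north-east: substrate 0.60 M; second catalyst 0.05 mol%; temperature 55 °C; run made earlier
- south-east: substrate 0.40 M; second catalyst 0.1 mol%; temperature 35 °C; run made earlier
- spring: substrate 0.40 M; second catalyst 0.05 mol%; temperature 40 °C; time 20 h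
- autumn: substrate 0.40 M; second catalyst 0.05 mol%; temperature 55 °C; time 20 h
- summer: substrate 0.40 M; second catalyst 0.05 mol%; temperature 70 °C; time 20 h

- west (time / h: target / %, substrate / %): 1.33: 1.5, 95.8; 2.00: 1.5, 91.5; 4.00: 4.3, 83.4; 6.00: 5.6, 76.3; 10.0: 14.6, 63.1; 15.0: 20.1, 47.6
- north-east (time / h: target / %, substrate / %): 0.500: 2.8, 84.3; 1.33: 10.9, 59.8; 3.00: 24.5, 22.1; 4.00: 27.0, 10.4; 6.00: 33.4, 2.8; 8.00: 34.4, 0
- south-east (time / h: target / %, substrate / %): 1.33: 2.6, 91.8; 2.50: 3.0, 85.3; 5.00: 12.3, 72.8; 8.00: 20.5, 54.0; 15.0: 30.7, 29.6

(standard deviation of a reading: 1 percentage point)

- in percentages every species weighs as the substrate in it: one side product counts as two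
- at the start none of reagent is dissolved
- the analysis behind the earlier runs scatters by 1 percentage point, standard deviation
- steps under discussion: substrate + free catalyst -> free catalyst + intermediate; reagent + second catalyst + intermediate -> second catalyst + target; substrate + target -> side product; gas <-> reagent

1. the flask that comes out highest in amount of target, in percent of the substrate charged, or "all alike" when all lie within 1.5 percentage points (spring / autumn / summer / all alike)
2. target at the end, in percent of the substrate charged, spring
3. target at the end, in percent of the substrate charged, autumn
4. target at the end, in percent of the substrate charged, summer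

But the reagent comes from a held gas. I took that transfer as the fast step and treated reagent as settled at 130 mM, whatever the charge. Both catalysts are loaded on the substrate, so at fixed temperature and loadings each remaining step then runs in proportion to the charge cA. Percentages should therefore follow one clock, θ = cA·t, the charge times the time: 480 M·min for autumn.

The earlier runs allowed a test on early substrate loss, −ln(substrate fraction)/θ. West gave 0.167 M⁻¹ h⁻¹ and south-east gave 0.159 M⁻¹ h⁻¹, close for a scatter of 1 percentage point.

So autumn's end should match north-east at 13.3 h. North-east's last reading, at 8.00 h, showed substrate 0% and target 34.4%, barely up from 33.4%. My own reckoning, read from that north-east value, therefore gave about 34.4% for autumn.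

The clock does not cross temperatures. But south-east at 15.0 h, colder and with more second catalyst, held more target than north-east at 3.00 h (30.7% against 24.5%), with substrate 29.6% against 22.1%. So I ranked spring above autumn and summer below it.

The forecast, made apart from my reckoning, named spring, with spring 38%, autumn 35.5%, above my 34.4%, and summer 23%, on the ground that “Side reaction has the highest barrier, so heat hurts”.

The flasks gave spring as highest, with spring 38.2%, autumn 34.2% and summer 29.3%.

    substrate + free catalyst → free catalyst + intermediate (k = 1.40 M⁻¹ h⁻¹, Ea = 57.0 kJ mol⁻¹)
    reagent + second catalyst + intermediate → second catalyst + target (k = 13000 M⁻² h⁻¹, Ea = 51.0 kJ mol⁻¹)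
    substrate + target → side product (k = 0.530 M⁻¹ h⁻¹, Ea = 81.0 kJ mol⁻¹)
    gas ⇌ reagent, rate k4*(csat - [reagent]) (kL = 7.90 h⁻¹)
    (constants at 40 °C)

Autumn's 34.2% at clock 480 M·min stands beside north-east's 34.4%, read at clock 288 M·min. Spring, with each setting moved alone by the same factor, ranked them as free catalyst (8.4 points), then substrate (3.3 points), then time (3.3 points), then second catalyst (0.97 points), with substrate and time level. At 2.00 h in autumn, substrate had a half-life of 3.0 h by the free-catalyst step and 6.3 h by the side step, so the free-catalyst step consumed it faster than the side step. Target in autumn was then made 2.09 times as fast as it was used up, each step taken net.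

The earlier runs and the new flask were computed for an exercise; noise was put on by code.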